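## The problem

Quiquesetinerviusin B (20) is a 2-aryl-2,3-dihydrobenzofuran neolignan. Ring A carries a methoxy group at C7 and, at C5 para to the ring oxygen O1, an (E)-propenyl chain ending in a 4-hydroxybenzoate. The furan ring carries a 4-hydroxy-3,5-dimethoxyphenyl group (ring B) at C2 and a 4-hydroxybenzoyloxymethyl group at C3. The two stereocentres are adjacent and trans, (2S,3R). Trans is also the more stable arrangement, so one centre can control the other, but the absolute configuration has to be brought in once from outside. The fragile parts are the cinnamyl-type ester (ionised by acid or zerovalent palladium, lost on hydrogenolysis), the two benzoates (no hydrolytic or strongly basic endgame) and the styrene double bond. C2 is fragile too: once the ring B phenol is free, base can open the C2–O1 bond through a para-quinone methide. Three phenols therefore have to be unmasked last under nearly neutral conditions; the two primary alcohols carry the same acyl group and need not be told apart. The feature that opens the structure is C3, which is bound to the ring A carbon C3a and to an exocyclic carbon that can be raised to the carboxyl level. That is the pattern left when the fused aryl carbon C4a of a flavanone moves from the carbonyl carbon C4 to C3, and a flavanone has a single stereocentre, C2, which catalysis can set.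

## Retrosynthesis

**Unmasking (20 ⇒ 19).** The three phenolic O–H bonds are traced back to O–Si bonds. Silyl ethers are chosen because fluoride buffered with acetic acid removes them without touching esters, the alkene or the cinnamyl C–O bond; benzyl ethers (hydrogenolysis) and acyl groups (hydrolysis) would not allow that. Ring B carries the bulkier triisopropylsilyl group because it has to pass through the acidic key step; the benzoates carry tert-butyldimethylsilyl groups, which are introduced late.

**Acyl C–O bonds (19 ⇒ 15 + 18).** Both ester bonds are cut at once, giving diol 15 and two equivalents of 4-(tert-butyldimethylsilyloxy)benzoic acid 18, which comes in one operation from 4-hydroxybenzoic acid 16. The forward reaction needs only a neutral double esterification of two primary alcohols.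

**C5–alkenyl bond (15 ⇒ 13 + 14).** The bond between C5 and the propenyl chain is cut to aryl bromide 13 and the (E)-alkenylboronic ester 14. The neighbouring option is a C5 ester homologated by reduction, oxidation, olefination and a second reduction; that costs four operations where the coupling costs one. The forward step must keep the (E) geometry and tolerate two free hydroxyl groups.

**Oxidation level at C3 (13 ⇒ 12).** The hydroxymethyl group is traced back to the methyl ester of 12. The reduction is placed before the coupling so that no basic step meets a C3–H that is alpha to an ester, benzylic and beta to an aryloxy leaving group.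

**Ring contraction (12 ⇒ 10).** The C3–C3a bond of 12 is cut and the ring A carbon is reattached to the ester carbon, which becomes the C4 ketone of (2S)-flavanone 10. This removes one stereocentre and turns the dihydrobenzofuran into a compound class that is made enantioselectively in one step. The forward reaction has to move C4a from C4 to C3, leave C2 untouched, place the ester trans to the aryl group, and prefer ring A migration over ring B migration. The bromine at C6 of 10 is inert to the oxidant, and halogenated flavanones are typical substrates of this rearrangement.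

**C2–aryl bond (10 ⇒ 4 + 9).** The bond between C2 and ring B is cut to chromone 4 and arylboronic acid 9. Against the chalcone cyclisation, which joins the same pieces but gives a racemate, this cut allows a catalytic enantioselective conjugate addition. The forward step must set C2 as (S) and leave the aryl bromide alone, which a cycle that stays at divalent palladium does.

**Chromone (4 ⇒ 2 ⇒ 1).** O1–C2 and C2–C3 are cut; C2 comes from a formamide acetal and the rest from acetophenone 2. The bromine of 2 is introduced by bromination of commercial 1-(2-hydroxy-3-methoxyphenyl)ethan-1-one 1, where the hydroxyl and acetyl groups direct to the same carbon.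

**Boronic acid (9 ⇒ 6 ⇒ 5).** The C–B bond goes back to the C–Br bond of silyl ether 6, and the O–Si bond to commercial 4-bromo-2,6-dimethoxyphenol 5.

## Roads not taken

**Alternative 1:** Formal [4+1] assembly of the dihydrofuran from an ortho-quinone methide and a benzylic sulfonium ylide. It cuts C2–C3 and O1–C2.
- Forward step: Cs2CO3 would expel sulfinate from sulfone A2 to give the quinone methide; a chiral sulfonium ylide carrying the silylated ring B would add to its exocyclic carbon; the phenoxide would then displace the sulfide to give A1.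
- Merits: both ring bonds and both stereocentres arise in one operation. The trans relationship follows from the anti betaine and the SN2 closure. C3 arrives at the alcohol oxidation level, which saves the ester reduction of the chosen plan. In convergence and oxidation economy this road is at least as good.
- Weak points: the quinone methide carries an alkyl substituent with alpha hydrogens and can tautomerise to the ortho-vinylphenol before the ylide arrives. The absolute configuration rests on a stoichiometric chiral sulfide. An electron-rich benzylic sulfonium salt tends to lose the sulfide by ionisation. A2 and the sulfonium salt each need several steps.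
- Comparison: the chosen plan sets against this a catalytic enantioselective step and a stereospecific rearrangement of a stable, isolable flavanone.

**Alternative 2:** Closure of O1–C2 from the open-chain 1,2-diarylpropane-1,3-diol A4.
- Forward step: acid would remove the methoxymethyl ethers and ionise the benzylic alcohol to a ring B quinone methide or cation, which the ring A phenol would trap to give A3, trans to the hydroxymethyl group.
- Merits: no oxidant comes near the electron-rich rings. The trans outcome is under thermodynamic control and is as reliable as in the chosen plan. The stereocentre that survives is set beforehand by well-understood auxiliary chemistry.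
- Weak points: A4 has to be built with its benzylic stereocentre by an auxiliary-based aldol or alkylation sequence of several steps. That centre is alpha to a carbonyl group and to an arene on the way and can epimerise. A3 emerges with a free ring B phenol beside a primary alcohol, so it must be protected again or the later acylation must be made selective.
- Comparison: stereochemical security is equal; the chosen plan is shorter and uses no stoichiometric chirality.

**Alternative 3:** Carbonylative oxypalladation, cutting O1–C2 and the C3–carbonyl bond.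
- Forward step: PdI2 with thiourea, CBr4, carbon monoxide and methanol would convert ortho-alkynylphenol A6 by 5-endo oxypalladation, CO insertion and methanolysis into benzofuran diester A5.
- Merits: the ring-forming step has no stereochemical issue. A6 comes from a Sonogashira coupling. Up to the racemic skeleton this is the shortest road of all and beats the chosen plan.
- Weak points: A5 is flat. Both stereocentres would have to be created by reducing a tetrasubstituted aromatic C2–C3 double bond with trans and absolute control. Dissolving-metal reduction gives the trans compound only as a racemate, and hydrogenation adds cis and would need an epimerisation. An aryl halide could not be carried through, which brings back the four-step ester homologation at C5.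
- Comparison: the chosen plan has its stereocentre in place before the five-membered ring exists and transfers it, which this road cannot match for a single enantiomer.

Key step: step 6

## Route

Assumption: (R)-t-BuPyOx is taken to deliver the aryl group to the face of chromone 4 that gives the (2S) configuration, by analogy with its sense on cyclic enones; if the sense proves opposite, the (S)-ligand is used and nothing else changes.

Step 1
Reactants: 1 1-(2-hydroxy-3-methoxyphenyl)ethan-1-one
Product: 2 1-(5-bromo-2-hydroxy-3-methoxyphenyl)ethan-1-one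
Conditions: Br2 (1.05 equiv), NaOAc, AcOH, rt
Reagents that add atoms: bromine, BrBr
Why: Electrophilic aromatic bromination; the hydroxyl group directs para (both ortho positions are occupied) and the acetyl group directs meta to the same carbon, as in the bromination of ortho-vanillin. The acetate buffer keeps acid-catalysed bromination of the methyl ketone in check.

Step 2
Reactants: 2 1-(5-bromo-2-hydroxy-3-methoxyphenyl)ethan-1-one
Product: 4 6-bromo-8-methoxy-4H-chromen-4-one, via enaminone 3 (not isolated)
Conditions: Me2NCH(OMe)2, toluene, 100 °C; then conc. HCl, CH2Cl2, 40 °C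
Reagents that add atoms: N,N-dimethylformamide dimethyl acetal, COC(OC)N(C)C
Why: Enaminone condensation at the methyl ketone, then acid-promoted conjugate addition of the phenol and loss of dimethylamine, is the standard chromone synthesis from 2-hydroxyacetophenones. The acetal supplies C2 of the chromone.

Step 3
Reactants: 5 4-bromo-2,6-dimethoxyphenol
Product: 6 (4-bromo-2,6-dimethoxyphenoxy)tri(propan-2-yl)silane
Conditions: i-Pr3SiCl, imidazole, DMF, 40 °C
Reagents that add atoms: chlorotri(propan-2-yl)silane, CC(C)[Si](Cl)(C(C)C)C(C)C
Why: Silylation of a phenol with a silyl chloride and imidazole; the triisopropylsilyl group is chosen because its aryl ethers resist the acid of step 6 and the base of step 8.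

Step 4
Reactants: 6 (4-bromo-2,6-dimethoxyphenoxy)tri(propan-2-yl)silane
Product: 9 [3,5-dimethoxy-4-(triisopropylsilyloxy)phenyl]boronic acid, via aryllithium 7 (not isolated), via lithium triisopropoxyborate 8 (not isolated)
Conditions: n-BuLi, THF, −78 °C; B(Oi-Pr)3, −78 °C → rt; aq. NH4Cl, then dilute HCl to pH 5
Reagents that add atoms: triisopropyl borate, CC(C)OB(OC(C)C)OC(C)C; water, O
Why: Bromine–lithium exchange, borylation and hydrolysis of the borate. The lithium sits para to the silyloxy group, so no silyl migration is possible, and the mild acidic work-up limits protodeboronation.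

Step 5
Reactants: 4 6-bromo-8-methoxy-4H-chromen-4-one; 9 [3,5-dimethoxy-4-(triisopropylsilyloxy)phenyl]boronic acid
Product: 10 (2S)-6-bromo-2-[3,5-dimethoxy-4-(triisopropylsilyloxy)phenyl]-8-methoxy-2,3-dihydro-4H-chromen-4-one
Conditions: Pd(OCOCF3)2 (5 mol %), (R)-4-tert-butyl-2-(pyridin-2-yl)-4,5-dihydrooxazole [(R)-t-BuPyOx, 6 mol %], NH4PF6 (30 mol %), H2O (5 equiv), ClCH2CH2Cl, 60 °C, air
Reagents that add atoms: none
Why: Enantioselective conjugate addition of an arylboronic acid to a chromone under cationic divalent palladium with a pyridine-oxazoline ligand, a known route to flavanones: transmetalation, insertion of the chromone C2–C3 double bond, protonation of the palladium enolate by water. C2 is set in the insertion step, where the tert-butyl group of the ligand blocks one face of the bound chromone. The cycle stays at divalent palladium, so the aryl bromide is not touched.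

Step 6
Reactants: 10 (2S)-6-bromo-2-[3,5-dimethoxy-4-(triisopropylsilyloxy)phenyl]-8-methoxy-2,3-dihydro-4H-chromen-4-one
Product: 12 methyl (2S,3S)-5-bromo-2-[3,5-dimethoxy-4-(triisopropylsilyloxy)phenyl]-7-methoxy-2,3-dihydro-1-benzofuran-3-carboxylate, via methyl enol ether 11 (not isolated)
Conditions: PhI(OAc)2 (1.2 equiv), HC(OMe)3 (solvent), conc. H2SO4 (0.3 equiv), rt
Reagents that add atoms: trimethyl orthoformate, COC(OC)OC
Why: Acid and trimethyl orthoformate convert ketone 10 into methyl enol ether 11, which attacks the trivalent iodine reagent at C3 on the face away from the pseudo-equatorial C2 aryl group; methanol adds to the oxocarbenium ion to give a C4 dimethyl ketal with a phenyliodanyl group at C3. As iodobenzene leaves, the ring A carbon C4a shifts from C4 to C3 with inversion at C3, pushed by the two methoxy groups on C4, and the dialkoxycarbenium ion at the former C4 loses a methyl group to become the methyl ester. The closest known reaction type is the oxidative ring contraction of flavanones with PhI(OAc)2 or Tl(NO3)3 in trimethyl orthoformate to trans methyl 2-aryl-2,3-dihydrobenzofuran-3-carboxylates, which has been applied to oxygenated neolignan precursors. The five-membered ring is closed by this 1,2-shift inside the six-membered ring, through a bridged, phenonium-like (formally 3-exo-tet) transition state that O1, ortho to the migrating carbon, stabilises. The new centre C3 is controlled by C2: iodine enters anti to the aryl group and the migrating bond replaces it from the opposite side, so the ester ends up trans to the aryl group, (2S,3S), which is also the more stable isomer. The step needs ring A migration to win over ring B migration (isoflavone), dehydrogenation (flavone) and ring opening at C2. This is secured by the pseudo-equatorial C3–I bond, which is antiperiplanar to C4–C4a but not to C2–aryl or C2–H. It is also secured by ring B itself, whose methoxy groups are meta to C2 and whose silyloxy group is twisted out of conjugation. C2 takes no part, and the triisopropylsilyl ether and the aryl bromide should be inert to the acid and the oxidant at room temperature.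

Step 7
Reactants: 12 methyl (2S,3S)-5-bromo-2-[3,5-dimethoxy-4-(triisopropylsilyloxy)phenyl]-7-methoxy-2,3-dihydro-1-benzofuran-3-carboxylate
Product: 13 [(2S,3R)-5-bromo-2-[3,5-dimethoxy-4-(triisopropylsilyloxy)phenyl]-7-methoxy-2,3-dihydro-1-benzofuran-3-yl]methanol
Conditions: i-Bu2AlH (2.5 equiv), CH2Cl2, −78 → 0 °C; aq. potassium sodium tartrate
Reagents that add atoms: none
Why: Ester reduction with i-Bu2AlH; aryl bromide, silyl ether and benzylic ether are inert at low temperature, and no base is present that could open the beta-aryloxy ester. The C3 descriptor changes from S to R only because the substituent priorities change.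

Step 8
Reactants: 13 [(2S,3R)-5-bromo-2-[3,5-dimethoxy-4-(triisopropylsilyloxy)phenyl]-7-methoxy-2,3-dihydro-1-benzofuran-3-yl]methanol; 14 (2E)-3-(4,4,5,5-tetramethyl-1,3,2-dioxaborolan-2-yl)prop-2-en-1-ol
Product: 15 (2E)-3-[(2S,3R)-2-[3,5-dimethoxy-4-(triisopropylsilyloxy)phenyl]-3-(hydroxymethyl)-7-methoxy-2,3-dihydro-1-benzofuran-5-yl]prop-2-en-1-ol
Conditions: PdCl2(dppf) (5 mol %), K2CO3, 1,4-dioxane/H2O (4:1), 80 °C
Reagents that add atoms: none
Why: Suzuki–Miyaura coupling of an aryl bromide with an (E)-alkenylboronic ester keeps the double-bond geometry and tolerates free hydroxyl groups. With the ester already reduced, C3–H is no longer acidic, so the carbonate base cannot open the ring.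

Step 9
Reactants: 16 4-hydroxybenzoic acid
Product: 18 4-(tert-butyldimethylsilyloxy)benzoic acid, via silyl ester 17 (not isolated)
Conditions: t-BuMe2SiCl (2.3 equiv), imidazole, DMF, rt; then AcOH/THF/H2O, rt
Reagents that add atoms: tert-butylchlorodimethylsilane, CC(C)(C)[Si](C)(C)Cl
Why: Silylation of phenol and acid, then selective hydrolysis of the far more labile silyl ester under mild aqueous acid, which leaves the aryl silyl ether.

Step 10
Reactants: 15 (2E)-3-[(2S,3R)-2-[3,5-dimethoxy-4-(triisopropylsilyloxy)phenyl]-3-(hydroxymethyl)-7-methoxy-2,3-dihydro-1-benzofuran-5-yl]prop-2-en-1-ol; 18 4-(tert-butyldimethylsilyloxy)benzoic acid (2.5 equiv)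
Product: 19 [(2S,3R)-5-[(1E)-3-{[4-(tert-butyldimethylsilyloxy)benzoyl]oxy}prop-1-en-1-yl]-2-[3,5-dimethoxy-4-(triisopropylsilyloxy)phenyl]-7-methoxy-2,3-dihydro-1-benzofuran-3-yl]methyl 4-(tert-butyldimethylsilyloxy)benzoate
Conditions: EDC·HCl (3 equiv), DMAP (0.3 equiv), CH2Cl2, 0 °C → rt
Reagents that add atoms: none
Why: Steglich esterification acylates both primary alcohols with the same acid, so no differentiation is needed. The neutral conditions spare the cinnamyl system and the silyl ethers.

Step 11
Reactants: 19 [(2S,3R)-5-[(1E)-3-{[4-(tert-butyldimethylsilyloxy)benzoyl]oxy}prop-1-en-1-yl]-2-[3,5-dimethoxy-4-(triisopropylsilyloxy)phenyl]-7-methoxy-2,3-dihydro-1-benzofuran-3-yl]methyl 4-(tert-butyldimethylsilyloxy)benzoate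
Product: 20 quiquesetinerviusin B, [(2S,3R)-2-(4-hydroxy-3,5-dimethoxyphenyl)-5-[(1E)-3-(4-hydroxybenzoyloxy)prop-1-en-1-yl]-7-methoxy-2,3-dihydro-1-benzofuran-3-yl]methyl 4-hydroxybenzoate
Conditions: n-Bu4NF (3.5 equiv), AcOH (3.5 equiv), THF, 0 °C → rt
Reagents that add atoms: none
Why: Fluoride cleaves aryl silyl ethers quickly. Buffering with AcOH keeps the liberated phenols protonated, which protects the benzoates from acyl transfer and C2 from opening through a para-quinone methide; neither stereocentre is touched.

## Compound list

1 | 1-(2-hydroxy-3-methoxyphenyl)ethan-1-one | CC(=O)c1cccc(OC)c1O | starting material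
2 | 1-(5-bromo-2-hydroxy-3-methoxyphenyl)ethan-1-one | CC(=O)c1cc(Br)cc(OC)c1O | intermediate
3 | (2E)-1-(5-bromo-2-hydroxy-3-methoxyphenyl)-3-(dimethylamino)prop-2-en-1-one | CN(C)/C=C/C(=O)c1cc(Br)cc(OC)c1O | intermediate
4 | 6-bromo-8-methoxy-4H-chromen-4-one | O=c1ccoc2c(OC)cc(Br)cc12 | intermediate
5 | 4-bromo-2,6-dimethoxyphenol | COc1cc(Br)cc(OC)c1O | starting material
6 | (4-bromo-2,6-dimethoxyphenoxy)tri(propan-2-yl)silane | COc1cc(Br)cc(OC)c1O[Si](C(C)C)(C(C)C)C(C)C | intermediate
7 | [3,5-dimethoxy-4-(triisopropylsilyloxy)phenyl]lithium | [Li]c1cc(OC)c(O[Si](C(C)C)(C(C)C)C(C)C)c(OC)c1 | intermediate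
8 | lithium [3,5-dimethoxy-4-(triisopropylsilyloxy)phenyl]tri(propan-2-yloxy)borate | [Li+].CC(C)O[B-](OC(C)C)(OC(C)C)c1cc(OC)c(O[Si](C(C)C)(C(C)C)C(C)C)c(OC)c1 | intermediate
9 | [3,5-dimethoxy-4-(triisopropylsilyloxy)phenyl]boronic acid | COc1cc(B(O)O)cc(OC)c1O[Si](C(C)C)(C(C)C)C(C)C | intermediate
10 | (2S)-6-bromo-2-[3,5-dimethoxy-4-(triisopropylsilyloxy)phenyl]-8-methoxy-2,3-dihydro-4H-chromen-4-one | COc1cc([C@H]2Oc3c(OC)cc(Br)cc3C(=O)C2)cc(OC)c1O[Si](C(C)C)(C(C)C)C(C)C | intermediate
11 | (2S)-6-bromo-2-[3,5-dimethoxy-4-(triisopropylsilyloxy)phenyl]-4,8-dimethoxy-2H-chromene | COc1cc([C@H]2Oc3c(OC)cc(Br)cc3C(OC)=C2)cc(OC)c1O[Si](C(C)C)(C(C)C)C(C)C | intermediate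
12 | methyl (2S,3S)-5-bromo-2-[3,5-dimethoxy-4-(triisopropylsilyloxy)phenyl]-7-methoxy-2,3-dihydro-1-benzofuran-3-carboxylate (2,3-trans) | COc1cc([C@H]2Oc3c(OC)cc(Br)cc3[C@@H]2C(=O)OC)cc(OC)c1O[Si](C(C)C)(C(C)C)C(C)C | intermediate
13 | [(2S,3R)-5-bromo-2-[3,5-dimethoxy-4-(triisopropylsilyloxy)phenyl]-7-methoxy-2,3-dihydro-1-benzofuran-3-yl]methanol | COc1cc([C@H]2Oc3c(OC)cc(Br)cc3[C@@H]2CO)cc(OC)c1O[Si](C(C)C)(C(C)C)C(C)C | intermediate
14 | (2E)-3-(4,4,5,5-tetramethyl-1,3,2-dioxaborolan-2-yl)prop-2-en-1-ol | OC/C=C/B1OC(C)(C)C(C)(C)O1 | starting material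
15 | (2E)-3-[(2S,3R)-2-[3,5-dimethoxy-4-(triisopropylsilyloxy)phenyl]-3-(hydroxymethyl)-7-methoxy-2,3-dihydro-1-benzofuran-5-yl]prop-2-en-1-ol | COc1cc([C@H]2Oc3c(OC)cc(/C=C/CO)cc3[C@@H]2CO)cc(OC)c1O[Si](C(C)C)(C(C)C)C(C)C | intermediate
16 | 4-hydroxybenzoic acid | OC(=O)c1ccc(O)cc1 | starting material
17 | tert-butyldimethylsilyl 4-(tert-butyldimethylsilyloxy)benzoate | CC(C)(C)[Si](C)(C)OC(=O)c1ccc(O[Si](C)(C)C(C)(C)C)cc1 | intermediate
18 | 4-(tert-butyldimethylsilyloxy)benzoic acid | CC(C)(C)[Si](C)(C)Oc1ccc(C(=O)O)cc1 | intermediate
19 | [(2S,3R)-5-[(1E)-3-{[4-(tert-butyldimethylsilyloxy)benzoyl]oxy}prop-1-en-1-yl]-2-[3,5-dimethoxy-4-(triisopropylsilyloxy)phenyl]-7-methoxy-2,3-dihydro-1-benzofuran-3-yl]methyl 4-(tert-butyldimethylsilyloxy)benzoate | COc1cc([C@H]2Oc3c(OC)cc(/C=C/COC(=O)c4ccc(O[Si](C)(C)C(C)(C)C)cc4)cc3[C@@H]2COC(=O)c2ccc(O[Si](C)(C)C(C)(C)C)cc2)cc(OC)c1O[Si](C(C)C)(C(C)C)C(C)C | intermediate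
20 | quiquesetinerviusin B, [(2S,3R)-2-(4-hydroxy-3,5-dimethoxyphenyl)-5-[(1E)-3-(4-hydroxybenzoyloxy)prop-1-en-1-yl]-7-methoxy-2,3-dihydro-1-benzofuran-3-yl]methyl 4-hydroxybenzoate | COc1cc([C@H]2Oc3c(OC)cc(/C=C/COC(=O)c4ccc(O)cc4)cc3[C@@H]2COC(=O)c2ccc(O)cc2)cc(OC)c1O | target

## Step count and risks

Total: 11 steps, each one-pot sequence counted as one. Longest linear sequence: 8 steps (steps 1, 2, 5, 6, 7, 8, 10, 11).

**Step 6 (key step).**
- Most likely failure: the 1,2-shift of ring B from C2 to C3 or dehydrogenation to the flavone competes with ring A migration. Acid may also cleave the silyl ether, after which the oxidant would attack the free ring B phenol. All of these are favoured by an electron-rich ring B.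
- Fallback: it sets out from 10 and returns at 12. Ring B is made electron-poor for the rearrangement.
  - 10 is desilylated with n-Bu4NF/AcOH to (2S)-6-bromo-2-(4-hydroxy-3,5-dimethoxyphenyl)-8-methoxy-2,3-dihydro-4H-chromen-4-one F1.
  - This is acetylated at once (Ac2O, pyridine) to 4-[(2S)-6-bromo-8-methoxy-4-oxo-3,4-dihydro-2H-chromen-2-yl]-2,6-dimethoxyphenyl acetate F2.
  - The same ring contraction then gives methyl (2S,3S)-2-(4-acetoxy-3,5-dimethoxyphenyl)-5-bromo-7-methoxy-2,3-dihydro-1-benzofuran-3-carboxylate F3.
  - Hydrazine acetate in DMF removes the aryl acetate without base, giving methyl (2S,3S)-5-bromo-2-(4-hydroxy-3,5-dimethoxyphenyl)-7-methoxy-2,3-dihydro-1-benzofuran-3-carboxylate F4.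
  - i-Pr3SiCl and imidazole return 12.

**Step 5.**
- Most likely failure: poor facial selectivity with the 8-methoxy chromone, or protodeboronation of the electron-rich boronic acid outrunning the addition.
- Fallback: it sets out from 4 and 9 and returns at 10. Stereocontrol is moved from the C–C bond formation to a resolution.
  - Addition with the achiral catalyst Pd(OCOCF3)2/2,2'-bipyridine gives racemic 6-bromo-2-[3,5-dimethoxy-4-(triisopropylsilyloxy)phenyl]-8-methoxy-2,3-dihydro-4H-chromen-4-one F5.
  - Noyori–Ikariya transfer hydrogenation with RuCl(p-cymene)[(R,R)-TsDPEN] and HCO2H/Et3N then acts as a kinetic resolution. The antipode of the catalyst is chosen so that the (2R) ketone is the fast one.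
  - The (2R) ketone is reduced to (2R,4R)-6-bromo-2-[3,5-dimethoxy-4-(triisopropylsilyloxy)phenyl]-8-methoxy-3,4-dihydro-2H-chromen-4-ol F6, and (2S)-ketone 10 is left behind and separated by chromatography.

**Step 8.**
- Most likely failure: protodeboronation of the alkenylboronic ester, isomerisation of the allylic alcohol to the saturated aldehyde by a palladium hydride, or loss of the aryl silyl ether in hot aqueous carbonate.
- Fallback: it sets out from 13 and returns at 15.
  - A Heck reaction with methyl acrylate (Pd(OAc)2, P(o-tol)3, Et3N, DMF, 100 °C) gives methyl (2E)-3-[(2S,3R)-2-[3,5-dimethoxy-4-(triisopropylsilyloxy)phenyl]-3-(hydroxymethyl)-7-methoxy-2,3-dihydro-1-benzofuran-5-yl]prop-2-enoate F7.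
  - i-Bu2AlH reduces F7 to 15.

**Step 11.**
- Most likely failure: the hindered ring B silyl ether cleaves more slowly than the activated benzoate silyl ethers. The longer exposure to fluoride invites acyl transfer or ester cleavage, and ring opening at C2 once the ring B phenoxide forms.
- Fallback: it sets out from 15 and returns at 20. The slow desilylation is done before any ester is present.
  - 15 is treated with n-Bu4NF/AcOH to give 4-[(2S,3R)-3-(hydroxymethyl)-5-[(1E)-3-hydroxyprop-1-en-1-yl]-7-methoxy-2,3-dihydro-1-benzofuran-2-yl]-2,6-dimethoxyphenol F8.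
  - Mitsunobu esterification with 18 (PPh3, diisopropyl azodicarboxylate, THF, 0 °C) acylates only the two alcohols. It gives [(2S,3R)-5-[(1E)-3-{[4-(tert-butyldimethylsilyloxy)benzoyl]oxy}prop-1-en-1-yl]-2-(4-hydroxy-3,5-dimethoxyphenyl)-7-methoxy-2,3-dihydro-1-benzofuran-3-yl]methyl 4-(tert-butyldimethylsilyloxy)benzoate F9.
  - KHF2 in MeOH at rt removes the two labile aryl silyl ethers and gives 20.

## Further compounds

F1 | step 6 | (2S)-6-bromo-2-(4-hydroxy-3,5-dimethoxyphenyl)-8-methoxy-2,3-dihydro-4H-chromen-4-one | COc1cc([C@H]2Oc3c(OC)cc(Br)cc3C(=O)C2)cc(OC)c1O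
F2 | step 6 | 4-[(2S)-6-bromo-8-methoxy-4-oxo-3,4-dihydro-2H-chromen-2-yl]-2,6-dimethoxyphenyl acetate | COc1cc([C@H]2Oc3c(OC)cc(Br)cc3C(=O)C2)cc(OC)c1OC(C)=O
F3 | step 6 | methyl (2S,3S)-2-(4-acetoxy-3,5-dimethoxyphenyl)-5-bromo-7-methoxy-2,3-dihydro-1-benzofuran-3-carboxylate | COc1cc([C@H]2Oc3c(OC)cc(Br)cc3[C@@H]2C(=O)OC)cc(OC)c1OC(C)=O
F4 | step 6 | methyl (2S,3S)-5-bromo-2-(4-hydroxy-3,5-dimethoxyphenyl)-7-methoxy-2,3-dihydro-1-benzofuran-3-carboxylate | COc1cc([C@H]2Oc3c(OC)cc(Br)cc3[C@@H]2C(=O)OC)cc(OC)c1O
F5 | step 5 | racemic 6-bromo-2-[3,5-dimethoxy-4-(triisopropylsilyloxy)phenyl]-8-methoxy-2,3-dihydro-4H-chromen-4-one | COc1cc(C2Oc3c(OC)cc(Br)cc3C(=O)C2)cc(OC)c1O[Si](C(C)C)(C(C)C)C(C)C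
F6 | step 5 | (2R,4R)-6-bromo-2-[3,5-dimethoxy-4-(triisopropylsilyloxy)phenyl]-8-methoxy-3,4-dihydro-2H-chromen-4-ol | COc1cc([C@@H]2Oc3c(OC)cc(Br)cc3[C@H](O)C2)cc(OC)c1O[Si](C(C)C)(C(C)C)C(C)C
F7 | step 8 | methyl (2E)-3-[(2S,3R)-2-[3,5-dimethoxy-4-(triisopropylsilyloxy)phenyl]-3-(hydroxymethyl)-7-methoxy-2,3-dihydro-1-benzofuran-5-yl]prop-2-enoate | COc1cc([C@H]2Oc3c(OC)cc(/C=C/C(=O)OC)cc3[C@@H]2CO)cc(OC)c1O[Si](C(C)C)(C(C)C)C(C)C
F8 | step 11 | 4-[(2S,3R)-3-(hydroxymethyl)-5-[(1E)-3-hydroxyprop-1-en-1-yl]-7-methoxy-2,3-dihydro-1-benzofuran-2-yl]-2,6-dimethoxyphenol | COc1cc([C@H]2Oc3c(OC)cc(/C=C/CO)cc3[C@@H]2CO)cc(OC)c1O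
F9 | step 11 | [(2S,3R)-5-[(1E)-3-{[4-(tert-butyldimethylsilyloxy)benzoyl]oxy}prop-1-en-1-yl]-2-(4-hydroxy-3,5-dimethoxyphenyl)-7-methoxy-2,3-dihydro-1-benzofuran-3-yl]methyl 4-(tert-butyldimethylsilyloxy)benzoate | COc1cc([C@H]2Oc3c(OC)cc(/C=C/COC(=O)c4ccc(O[Si](C)(C)C(C)(C)C)cc4)cc3[C@@H]2COC(=O)c2ccc(O[Si](C)(C)C(C)(C)C)cc2)cc(OC)c1O
A1 | alternative 1 | tert-butyl{[(2S,3R)-5-bromo-2-[4-(tert-butyldimethylsilyloxy)-3,5-dimethoxyphenyl]-7-methoxy-2,3-dihydro-1-benzofuran-3-yl]methoxy}dimethylsilane | COc1cc([C@H]2Oc3c(OC)cc(Br)cc3[C@@H]2CO[Si](C)(C)C(C)(C)C)cc(OC)c1O[Si](C)(C)C(C)(C)C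
A2 | alternative 1 | racemic 4-bromo-2-[2-(tert-butyldimethylsilyloxy)-1-(4-methylbenzenesulfonyl)ethyl]-6-methoxyphenol | COc1cc(Br)cc(C(CO[Si](C)(C)C(C)(C)C)S(=O)(=O)c2ccc(C)cc2)c1O
A3 | alternative 2 | 4-[(2S,3R)-5-bromo-3-(hydroxymethyl)-7-methoxy-2,3-dihydro-1-benzofuran-2-yl]-2,6-dimethoxyphenol | COc1cc([C@H]2Oc3c(OC)cc(Br)cc3[C@@H]2CO)cc(OC)c1O
A4 | alternative 2 | (2R)-2-[5-bromo-3-methoxy-2-(methoxymethoxy)phenyl]-1-[3,5-dimethoxy-4-(methoxymethoxy)phenyl]propane-1,3-diol, either C1 epimer | COCOc1c(OC)cc(Br)cc1[C@@H](C(O)c1cc(OC)c(OCOC)c(OC)c1)CO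
A5 | alternative 3 | dimethyl 2-[3,5-dimethoxy-4-(methoxymethoxy)phenyl]-7-methoxy-1-benzofuran-3,5-dicarboxylate | COc1cc(-c2oc3c(OC)cc(C(=O)OC)cc3c2C(=O)OC)cc(OC)c1OCOC
A6 | alternative 3 | methyl 3-{[3,5-dimethoxy-4-(methoxymethoxy)phenyl]ethynyl}-4-hydroxy-5-methoxybenzoate | COC(=O)c1cc(OC)c(O)c(C#Cc2cc(OC)c(OCOC)c(OC)c2)c1
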